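The earlier runs and the new flask stem from a simulated flask with constants of no real substance.

The spring run was my way in, because it is the clearest early look at over-reaction product.

| setting | spring | winter | amber | violet | red | ochre |
|---|---|---|---|---|---|---|
| starting material | 0.20 M | 0.20 M | 0.10 M | 0.20 M | 0.20 M | 0.10 M |
| coupling partner | 0.19 M | 0.19 M | 0.190 M | 0.400 M | 0.190 M | 0.400 M |
| protic impurity | 4 mM | 4 mM | 4.00 mM | 4.00 mM | 4.00 mM | 4.00 mM |
| free catalyst | 0.15 mM | 0.050 mM | 0.10 mM | 0.10 mM | 0.10 mM | 0.10 mM |
| remark | run made earlier | run made earlier |  |  |  |  |
| time |  |  | 40 min | 40 min | 40 min | 40 min |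

| run | time / min | target / % | over-reaction product / % |
|---|---|---|---|
| spring | 0.667 | 0.7 | 0 |
| spring | 2.00 | 1.6 | 0 |
| spring | 4.00 | 3.3 | 0.6 |
| spring | 6.00 | 3.9 | 1.4 |
| spring | 8.00 | 4.7 | 0.6 |
| winter | 0.667 | 0.1 | 0.3 |
| winter | 2.00 | 0.5 | 0 |
| winter | 4.00 | 1.0 | 0.3 |
| winter | 6.00 | 0.3 | 0.8 |
| winter | 8.00 | 0.9 | 0.1 |

(standard deviation of a reading: 0.5 percentage points)

* all flasks from highest to lowest share of target in all that became target or over-reaction product, at 40 min (amber / violet / red / ochre)
* the share of target in all that became target or over-reaction product of the flask you put first, at 40 min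
* the share of target in all that became target or over-reaction product of the flask you put last, at 40 min



1. I assumed target is made at a steady rate and lost pseudo-first-order, with a rate constant proportional to free catalyst and coupling partner. The exposure, x, is that constant times the time. The share is then one minus e to the minus x, over x, whatever the making rate, and early on x is twice the ratio of over-reaction product to target.

2. Estimate: the last spring reading gave 0.255. Scaled by catalyst, partner and time, the exposure of red came to 0.851, so its share was about 67.3 %, resting on one scattered reading. Bound from above: that reading less one scatter gave red an exposure of 0.142 and a share of 93.2 %.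

3. Bound from below: over-reaction product cannot fall, so I took its highest reading, at 6.00 min, less one scatter. That gave red an exposure of 2.05 and a share of 42.5 %.

4. Ochre has more partner, which took its bracket to 22.8 % to 86.5 %. Charges alone tied red with amber and violet with ochre.

The forecast, red > amber > violet > ochre, put 64 % and 39 % inside these brackets and called its order tentative: “These near-ties are tentative”.

The flasks gave red > amber > violet > ochre, with red at 67.4 % and ochre at 39.5 %, each inside its bracket.

    catalyst intermediate C → released group + catalyst intermediate D (k = 1350 min⁻¹)
    starting material + protic impurity → quenched substrate (k = 1.30 M⁻¹ min⁻¹)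
    starting material + free catalyst ⇌ catalyst intermediate A (K = 1.50 M⁻¹, k = 43600 M⁻¹ min⁻¹)
    coupling partner + catalyst intermediate A ⇌ catalyst intermediate B (K = 173 M⁻¹, k = 324 M⁻¹ min⁻¹)
    catalyst intermediate D → free catalyst + target (k = 39.5 min⁻¹)
    catalyst intermediate B → catalyst intermediate C (k = 1010 min⁻¹)
    coupling partner + free catalyst + target → free catalyst + over-reaction product (k = 2030 M⁻² min⁻¹)

In red, catalyst intermediate A went on forming through the run, its turnover half done by 18.3 min, close to half of the time, while target was being turned over. At 40 min red held 64.7 % of its catalyst free and 75.7 % of its partner, amber 79.0 % and 83.9 %. Scaling the exposure by these products broke the tie: amber reached 1.15, a share of 59.4 % against the flask's 59.8 %.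

A neighbour of red, charged with 6.0 × 10⁻⁵ M of free catalyst, scales to an exposure of 0.511 and a share of 78.3 %. The computed flask gives 78.1 %.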